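**Assumption:** the target SMILES contains no stereocenters. Shanciguol is achiral, so there is no enantiomer to control and no stereochemical step is needed.

## Retrosynthetic overview
- Shanciguol (**1**) is the pentaphenol of pentamethyl ether **2**, so the last step is a global O-demethylation.
- **2** comes from a double Friedel–Crafts benzylation of 3,3',5-trimethoxybibenzyl (**3**) with 4-methoxybenzyl alcohol (**4**). The two open positions ortho to the phenethyl group (each ortho to one OMe and para to the other) are the most nucleophilic sites of the resorcinol dimethyl ether ring.
- **3** comes from Sonogashira coupling of 3,5-dimethoxyphenylacetylene (**6**) with 3-iodoanisole (**7**) to give alkyne **5**, then hydrogenation.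
- Only the central ring's substituents are installed late. The other two aryl rings are already complete in the starting materials.

## Route

**Step 1**
Reactants: **6** 1-ethynyl-3,5-dimethoxybenzene; **7** 3-iodoanisole
Product: **5** 1,3-dimethoxy-5-[(3-methoxyphenyl)ethynyl]benzene
Conditions: PdCl2(PPh3)2 (2 mol%), CuI (4 mol%), Et3N/THF, 25 °C
Reagents that add atoms: none
Why: Sonogashira coupling joins the terminal alkyne to the aryl iodide selectively, and the methyl ethers are inert.

**Step 2**
Reactants: **5**
Product: **3** 1,3-dimethoxy-5-[2-(3-methoxyphenyl)ethyl]benzene (3,3',5-trimethoxybibenzyl)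
Conditions: H2 (1 atm), 10% Pd/C, EtOAc, 25 °C
Reagents that add atoms: none (H2 adds only hydrogen)
Why: Catalytic hydrogenation reduces the diarylalkyne fully to the bibenzyl. The aryl methyl ethers are untouched and no stereocenter is formed.

**Step 3**
Reactants: **3**; **4** 4-methoxybenzyl alcohol (2.4 equiv)
Product: **2** 1,5-dimethoxy-2,4-bis(4-methoxybenzyl)-3-[2-(3-methoxyphenyl)ethyl]benzene
Conditions: **4** (2.4 equiv, added portionwise), Bi(OTf)3 (5 mol%), MeNO2, 40 °C
Reagents that add atoms: none (the benzyl group comes from reactant **4**; the catalyst is not incorporated)
Why: Lewis-acid ionization of **4** gives the 4-methoxybenzyl cation, which attacks the most nucleophilic arene in an electrophilic aromatic substitution (Friedel–Crafts benzylation). This is the resorcinol-diether ring, at the positions ortho to one OMe, para to the other and flanking the phenethyl chain; the C4 position between the two OMe groups is less reactive, as in the Vilsmeier formylation of orcinol dimethyl ether. The other two rings are much less nucleophilic. The second benzylation is directed to the symmetry-related open position, giving the 2,6-bis-benzyl pattern.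

**Step 4**
Reactants: **2**
Product: **1** Shanciguol
Conditions: BBr3 (10 equiv), CH2Cl2, −78 → 25 °C, 12 h; quench with MeOH
Reagents that add atoms: none (Br is lost as MeBr/B–O species; the OH oxygens come from the existing OMe oxygens)
Why: BBr3 cleaves all five aryl methyl ethers by Lewis-acid-assisted demethylation. The diarylmethane and bibenzyl CH2 groups are stable, and there are no stereocenters to scramble.

## Checks performed
- **Structure match:** the central ring has the phenethyl group at C1, OH at C3 and C5, 4-hydroxybenzyl at C2 and C6, and H at C4. The phenethyl's aryl ring carries a 3-OH, and the two benzyl rings carry 4-OH. This matches the target SMILES.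
- **Atom count:** **2** is C33H36O5; removing five CH2 units gives C28H26O5, which is the target formula.
- **Functional-group survival:** only aryl methyl ethers are present until step 4; they survive Pd/Cu coupling, hydrogenation and the mild Lewis acid in step 3.
- **Stereochemistry:** there are no stereocenters, so nothing can be set or scrambled.

## Compound list
1 | Shanciguol, 3,3',5-trihydroxy-2,6-bis(4-hydroxybenzyl)bibenzyl | Oc1ccc(Cc2c(O)cc(O)c(Cc3ccc(O)cc3)c2CCc2cccc(O)c2)cc1 | target
2 | 1,5-dimethoxy-2,4-bis(4-methoxybenzyl)-3-[2-(3-methoxyphenyl)ethyl]benzene (pentamethyl ether of **1**) | COc1ccc(Cc2c(OC)cc(OC)c(Cc3ccc(OC)cc3)c2CCc2cccc(OC)c2)cc1 | intermediate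
3 | 1,3-dimethoxy-5-[2-(3-methoxyphenyl)ethyl]benzene (3,3',5-trimethoxybibenzyl) | COc1cccc(CCc2cc(OC)cc(OC)c2)c1 | intermediate
4 | 4-methoxybenzyl alcohol | COc1ccc(CO)cc1 | starting material
5 | 1,3-dimethoxy-5-[(3-methoxyphenyl)ethynyl]benzene | COc1cccc(C#Cc2cc(OC)cc(OC)c2)c1 | intermediate
6 | 1-ethynyl-3,5-dimethoxybenzene | COc1cc(C#C)cc(OC)c1 | starting material
7 | 3-iodoanisole | COc1cccc(I)c1 | starting material

**Total step count:** 4
**Longest linear sequence:** 4 steps (6 → 5 → 3 → 2 → 1)

## Three steps most likely to fail
1. **Step 3 (double benzylation).** Risks are a 2,4-bis-benzyl regioisomer, tribenzylation, and self-condensation of the 4-methoxybenzyl cation.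
   - Fallback: change the approach to a regiodefined cross-coupling. Dibrominate **3** with NBS (2.1 equiv), confirm the 2,6-dibromide, then double Negishi or Suzuki coupling with 4-methoxybenzylzinc chloride or potassium 4-methoxybenzyltrifluoroborate.
2. **Step 4 (pentademethylation).** BBr3 may leave partially demethylated products or cause acid-mediated benzylic cleavage of the electron-rich bis-benzyl resorcinol.
   - Fallback: use nucleophilic SN2 demethylation with NaSEt in DMF at 130 °C, which avoids strong Lewis acid.
3. **Step 1 (Sonogashira).** Glaser homocoupling of the electron-rich terminal alkyne would lower the yield.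
   - Fallback: switch to a Wittig/hydrogenation route. Convert 3,5-dimethoxybenzyl bromide to its phosphonium salt, do the Wittig reaction with 3-methoxybenzaldehyde, then hydrogenate the stilbene to give **3**.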